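**Plan**

- Numbering: drimane numbering for the terpenoid (ring A = C1–C5 and C10, ring B = C5–C10, C11 = benzylic CH2 on C9, C12 = methyl on C8); primed locants for the arene (C1′ carries C11, O2′ is the sulfated oxygen, O3′ the free phenol, C5′ carries CH2OH).
- Cuts: O2′–S (late sulfation); C9–C10 (ring B, intramolecular Heck); C6–C7 (copper-catalysed sp3–sp3 coupling); C8–C12 together with C9–I (anti-carbomagnesiation/iodination of an alkyne); C11–alkyne carbon (benzyl–alkynyl coupling).
- Enabling feature: quaternary C10 carries C9 of the tetrasubstituted C8=C9 alkene and is flanked by C5–H, so a C9 vinylpalladium held on C5 through C8–C7–C6 can insert a ring A C10=C1 alkene and close ring B.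
- Forward order: ring A first (cationic cyclisation of geranic acid, resolution); the arene from 5-bromovanillin is extended to the chain C1′–C11–C9(I)=C8(C12)–C7; C7 is joined to C6; ring B is closed last; then O2′ release, sulfation, hydrogenation/debenzylation and desilylation.
- Stereochemistry: C5 (R) from resolution of α-cyclogeranic acid; C10 (S) from C5 through the tether in the Heck step (cis ring fusion); the (Z)-iodoalkene geometry from chelation-controlled anti addition.

Key step: step 16

Remark: the target is drawn as the free hydrogen sulfate; it is liberated only in the last work-up and would be stored as its sodium salt.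
Remark: which enantiomer of 1-phenylethylamine gives the less soluble salt with the (R)-acid must be settled by a trial crystallisation.
Abbreviation: Ar = 3-(benzyloxy)-2-(methoxymethoxy)-5-({[tri(propan-2-yl)silyl]oxy}methyl)phenyl (C1′ is the point of attachment; O2′ MOM, O3′ benzyl, C5′ CH2OTIPS).

**Route**

Step 1
Reactants: 1 geranic acid
Product: 2 (±)-α-cyclogeranic acid (rac-2,6,6-trimethylcyclohex-2-ene-1-carboxylic acid)
Conditions: 85% H3PO4, toluene, 90 °C; crystallise from hexane
Reagents that add atoms: none
Why: Brønsted-acid-promoted cationic cyclisation of a 1,5-diene (protonation of the terminal trisubstituted alkene, ring closure onto the conjugated alkene, proton loss to the endocyclic trisubstituted position) is the classical entry to α-cyclogeranic acid, obtained here as the racemate.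

Step 2
Reactants: 2 (±)-α-cyclogeranic acid; 3 1-phenylethylamine (the enantiomer that delivers the (R)-acid as the less soluble salt)
Product: 4 1-phenylethylammonium (R)-2,6,6-trimethylcyclohex-2-ene-1-carboxylate
Conditions: acetone, reflux then 4 °C; recrystallise from acetone to constant rotation
Reagents that add atoms: none
Why: Classical resolution through diastereomeric ammonium carboxylate salts, whose different solubilities should leave the salt of the (R)-acid after repeated crystallisation, so that the stereocentre that becomes C5 of the target is fixed here.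

Step 3
Reactants: 4 1-phenylethylammonium (R)-α-cyclogeranate
Product: 5 (R)-α-cyclogeraniol ([(1R)-2,6,6-trimethylcyclohex-2-en-1-yl]methanol)
Conditions: LiAlH4 (excess), THF, 0 °C to reflux; aq. NaOH work-up; amine removed with 1 M HCl
Reagents that add atoms: none
Why: Hydride reduction of a carboxylate with LiAlH4 gives the primary alcohol, and because hydride does not enolise the carboxylate the configuration at the α-carbon is carried over unchanged.

Step 4
Reactants: 5 (R)-α-cyclogeraniol
Product: 6 (R)-α-cyclogeranyl iodide ((6R)-6-(iodomethyl)-1,5,5-trimethylcyclohex-1-ene)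
Conditions: I2, PPh3, imidazole, toluene, 60 °C
Reagents that add atoms: iodine, SMILES II
Why: Appel-type iodination, in which the alkoxyphosphonium ion of the primary alcohol is displaced by iodide at the CH2 carbon (SN2), so the neighbouring stereocentre and the ring alkene are not touched.

Step 5
Reactants: 7 5-bromovanillin
Product: 8 3-bromo-4,5-dihydroxybenzaldehyde
Conditions: AlCl3, pyridine, CH2Cl2, reflux; then 2 M HCl
Reagents that add atoms: none
Why: Lewis-acid-mediated O-demethylation of an ortho-hydroxyanisole, in which AlCl3 is chelated between the free phenol and the methoxy oxygen and pyridine removes the activated methyl group by SN2, so only this ether is cleaved and the aldehyde and the bromide survive.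

Step 6
Reactants: 8 3-bromo-4,5-dihydroxybenzaldehyde
Product: 9 3-bromo-5-hydroxy-4-(methoxymethoxy)benzaldehyde
Conditions: MOMCl (1.05 equiv), K2CO3 (1.0 equiv), acetone, 0 °C to rt
Reagents that add atoms: chloromethyl methyl ether, SMILES COCCl
Why: Regioselective Williamson-type O-alkylation, because the hydroxyl para to the aldehyde and ortho to bromine is the more acidic one, so one equivalent of a weak base forms mainly its phenoxide and the MOM group caps the oxygen that will become the sulfated O2′.

Step 7
Reactants: 9 3-bromo-5-hydroxy-4-(methoxymethoxy)benzaldehyde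
Product: 10 3-(benzyloxy)-5-bromo-4-(methoxymethoxy)benzaldehyde
Conditions: BnBr, K2CO3, DMF, rt
Reagents that add atoms: benzyl bromide, SMILES BrCc1ccccc1
Why: Williamson ether synthesis on the remaining phenol puts a benzyl ether on the future O3′, a group that cannot migrate to the neighbouring oxygen and stays until the final hydrogenolysis.

Step 8
Reactants: 10 3-(benzyloxy)-5-bromo-4-(methoxymethoxy)benzaldehyde
Product: 11 [3-(benzyloxy)-5-bromo-4-(methoxymethoxy)phenyl]methanol
Conditions: NaBH4, MeOH–THF, 0 °C
Reagents that add atoms: none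
Why: Chemoselective hydride reduction of the aryl aldehyde with NaBH4 gives the benzylic alcohol that is the C5′ CH2OH of the target.

Step 9
Reactants: 11 [3-(benzyloxy)-5-bromo-4-(methoxymethoxy)phenyl]methanol
Product: 12 aryl bromide ArBr ({[3-(benzyloxy)-5-bromo-4-(methoxymethoxy)benzyl]oxy}tri(propan-2-yl)silane)
Conditions: TIPSCl, imidazole, DMF, rt
Reagents that add atoms: chlorotri(propan-2-yl)silane, SMILES CC(C)[Si](Cl)(C(C)C)C(C)C
Why: Silylation of the primary alcohol gives an ether that withstands organolithium and Grignard reagents, palladium catalysis, ZnBr2 and hydrogenolysis yet falls to fluoride at the end, and it avoids a benzyl ether on a benzylic alcohol, which could be hydrogenolysed at the wrong C–O bond.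

Step 10
Reactants: 12 aryl bromide ArBr
Product: 15 benzylic alcohol ArCH2OH, via aryllithium 13 (not isolated), via aldehyde 14 (not isolated)
Conditions: n-BuLi, THF, −78 °C; DMF, −78 to 0 °C; MeOH then NaBH4, 0 °C
Reagents that add atoms: N,N-dimethylformamide, SMILES CN(C)C=O
Why: Bromine–lithium exchange (favoured by the ortho MOM ether), formylation of the aryllithium with DMF and in situ NaBH4 reduction place the C11 carbon on C1′ without isolation of the aldehyde.

Step 11
Reactants: 15 benzylic alcohol ArCH2OH
Product: 16 benzylic bromide ArCH2Br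
Conditions: CBr4, PPh3, CH2Cl2, 0 °C
Reagents that add atoms: tetrabromomethane, SMILES BrC(Br)(Br)Br
Why: Appel bromination converts the benzylic alcohol into the bromide under neutral conditions that MOM, benzyl and TIPS ethers tolerate.

Step 12
Reactants: 16 benzylic bromide ArCH2Br; 17 propargyl alcohol
Product: 19 4-Ar-but-2-yn-1-ol, via propargyl dimagnesium salt 18 (not isolated)
Conditions: 17 (3 equiv), EtMgBr (6 equiv), THF, 0 °C to rt; CuCl (10 mol %); then 16, THF, 50 °C
Reagents that add atoms: none
Why: Copper-catalysed sp–sp3 coupling of an alkynylmagnesium reagent with a benzylic bromide (SN2) forms the C11–alkyne bond, and since the magnesium alkoxide end of 18 does not react with the bromide no protecting group is needed.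

Step 13
Reactants: 19 4-Ar-but-2-yn-1-ol; 20 methylmagnesium bromide
Product: 22 (2Z)-4-Ar-3-iodo-2-methylbut-2-en-1-ol, via vinylmagnesium chelate 21 (not isolated)
Conditions: MeMgBr (5 equiv), CuI (20 mol %), THF, 0 to 40 °C; then I2, THF, −40 to 0 °C
Reagents that add atoms: iodine, SMILES II
Why: Copper-catalysed anti-carbomagnesiation of a propargylic alcohol delivers methyl to the alkyne carbon next to the carbinol carbon (C8) and magnesium to the distal carbon (C9) on the opposite face, where the alkoxide oxygen holds it in the five-membered chelate 21, and iodinolysis with retention gives the (Z)-iodoalkene with iodine cis to CH2OH (C7) and C11 cis to C12.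

Step 14
Reactants: 22 (2Z)-4-Ar-3-iodo-2-methylbut-2-en-1-ol
Product: 23 (2Z)-4-Ar-1-bromo-3-iodo-2-methylbut-2-ene
Conditions: CBr4, PPh3, CH2Cl2, −20 °C
Reagents that add atoms: tetrabromomethane, SMILES BrC(Br)(Br)Br
Why: Appel bromination of the primary allylic alcohol proceeds by SN2 at C7, the fully substituted γ-carbon blocks SN2′ attack and the tetrasubstituted iodoalkene keeps its geometry.

Step 15
Reactants: 6 (R)-α-cyclogeranyl iodide; 23 (2Z)-4-Ar-1-bromo-3-iodo-2-methylbut-2-ene
Product: 25 (Z)-vinyl iodide ((2Z)-1-Ar-2-iodo-3-methyl-5-[(1R)-2,6,6-trimethylcyclohex-2-en-1-yl]pent-2-ene), via Grignard reagent 24 (not isolated)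
Conditions: 6, Mg, THF, 40 °C; then 23, Li2CuCl4 (5 mol %), THF, −40 to 0 °C
Reagents that add atoms: none
Why: Copper-catalysed cross-coupling of a primary alkyl Grignard reagent with a primary allylic bromide forms C6–C7 at C7 because the γ-carbon C9 is fully substituted, the vinyl iodide reacts far more slowly than the allylic bromide at low temperature, and C5 is not involved, so its configuration is kept.

Step 16
Reactants: 25 (Z)-vinyl iodide
Product: 26 cis-fused diene ((5R,10S)-11-Ar-drima-1,8-diene: C1=C2 and C8=C9, methyl on C10 cis to H5)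
Conditions: Pd(OAc)2 (10 mol %), PPh3 (40 mol %), Ag2CO3 (2 equiv), MeCN, 80 °C
Reagents that add atoms: none
Why: Zerovalent palladium (formed in situ from Pd(OAc)2 and PPh3) inserts into the C9–I bond with retention of the alkene geometry, the resulting vinylpalladium (divalent palladium, made cationic by Ag2CO3) adds syn across the ring A C10=C1 alkene so that C9 bonds to C10 and palladium moves to C1, and syn β-hydride elimination towards C2 (C10 has no hydrogen) releases the C1=C2 alkene and returns the catalyst. The closest known reaction type is the intramolecular Heck cyclisation of a vinyl halide onto a trisubstituted cycloalkene that creates a quaternary carbon in a cis-fused bicycle. Ring B closes in the 6-exo-trig mode (C9–C8–C7–C6–C5–C10), the 7-endo alternative at C1 being geometrically disfavoured for this four-atom tether. The new stereocentre C10 is controlled by C5: the tether starts at this allylic carbon, so the vinylpalladium can reach only the alkene face on which C6 lies and the C10 methyl group ends cis to H5. The step needs this facial selectivity, exo regioselectivity and an intact tetrasubstituted alkene; they are secured by the C5 stereocentre of 25, by the tether length and by the (Z) geometry of the iodide (iodine cis to C7), which places C8=C9 inside the new ring with C11 and C12 already attached, while any migration of the ring A alkene is harmless because that alkene is hydrogenated in step 19.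

Step 17
Reactants: 26 cis-fused diene
Product: 27 phenol (26 with O2′–H in place of the MOM ether)
Conditions: ZnBr2, n-PrSH, CH2Cl2, 0 °C, 10 min
Reagents that add atoms: none
Why: Lewis acid–thiol cleavage of an aryl MOM acetal, in which ZnBr2 activates the acetal and the thiol traps the methoxymethyl cation within minutes, so no protic acid is present that could add the freed phenol across C8=C9 or cleave the TIPS ether.

Step 18
Reactants: 27 phenol
Product: 28 sodium aryl sulfate (27 with O2′–SO3Na)
Conditions: SO3·pyridine (4 equiv), pyridine, 40 °C; aq. NaHCO3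
Reagents that add atoms: sulfur trioxide–pyridine complex, SMILES [O-]S(=O)(=O)[n+]1ccccc1; sodium hydrogen carbonate, SMILES [Na+].OC([O-])=O
Why: O-Sulfation of a phenol with the SO3·pyridine complex can only occur at O2′, the single free hydroxyl, so the position of the sulfate is fixed by the protecting-group pattern, and the weakly basic medium leaves the alkenes and the benzyl and silyl ethers alone.

Step 19
Reactants: 28 sodium aryl sulfate
Product: 29 sodium salt of the O3′-free ring A saturated sulfate (C5′ CH2OTIPS retained)
Conditions: H2 (1 atm), 10% Pd/C, MeOH–EtOAc, rt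
Reagents that add atoms: none
Why: Heterogeneous catalytic hydrogenation with concurrent O-benzyl hydrogenolysis saturates the cis-disubstituted C1=C2 alkene and cleaves the aryl benzyl ether, whereas the tetrasubstituted C8=C9 alkene next to quaternary C10, the aryl sulfate and the benzylic silyl ether are expected to persist, and no stereocentre is formed or disturbed.

Step 20
Reactants: 29 sodium salt of the silyl-protected sulfate
Product: 30 target ((5R,10S)-11-[3-hydroxy-5-(hydroxymethyl)-2-(sulfooxy)phenyl]drim-8-ene, 5,10-cis)
Conditions: TBAF, THF, 0 °C to rt; sulfonic acid cation-exchange resin (H+ form), MeOH–H2O, 0 °C; lyophilise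
Reagents that add atoms: none
Why: Fluoride-mediated desilylation (driven by the strong Si–F bond) frees the primary alcohol under conditions to which an aryl sulfate monoester is inert, and cation exchange converts the salt into the hydrogen sulfate drawn for the target.

**Compound list**

1 | geranic acid ((2E)-3,7-dimethylocta-2,6-dienoic acid) | CC(C)=CCC/C(C)=C/C(=O)O | starting material
2 | (±)-α-cyclogeranic acid | CC1=CCCC(C)(C)C1C(=O)O | intermediate
3 | 1-phenylethylamine (one enantiomer; amine stereocentre left unspecified in the SMILES of 3 and 4) | CC(N)c1ccccc1 | starting material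
4 | 1-phenylethylammonium (R)-2,6,6-trimethylcyclohex-2-ene-1-carboxylate | CC1=CCCC(C)(C)[C@H]1C(=O)[O-].CC([NH3+])c1ccccc1 | intermediate
5 | (R)-α-cyclogeraniol | CC1=CCCC(C)(C)[C@H]1CO | intermediate
6 | (R)-α-cyclogeranyl iodide | CC1=CCCC(C)(C)[C@H]1CI | intermediate
7 | 5-bromovanillin (3-bromo-4-hydroxy-5-methoxybenzaldehyde) | COc1cc(C=O)cc(Br)c1O | starting material
8 | 3-bromo-4,5-dihydroxybenzaldehyde | O=Cc1cc(O)c(O)c(Br)c1 | intermediate
9 | 3-bromo-5-hydroxy-4-(methoxymethoxy)benzaldehyde | COCOc1c(O)cc(C=O)cc1Br | intermediate
10 | 3-(benzyloxy)-5-bromo-4-(methoxymethoxy)benzaldehyde | COCOc1c(OCc2ccccc2)cc(C=O)cc1Br | intermediate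
11 | [3-(benzyloxy)-5-bromo-4-(methoxymethoxy)phenyl]methanol | COCOc1c(OCc2ccccc2)cc(CO)cc1Br | intermediate
12 | aryl bromide ArBr | COCOc1c(OCc2ccccc2)cc(CO[Si](C(C)C)(C(C)C)C(C)C)cc1Br | intermediate
13 | aryllithium ArLi | [Li]c1cc(CO[Si](C(C)C)(C(C)C)C(C)C)cc(OCc2ccccc2)c1OCOC | intermediate (not isolated)
14 | aldehyde ArCHO | O=Cc1cc(CO[Si](C(C)C)(C(C)C)C(C)C)cc(OCc2ccccc2)c1OCOC | intermediate (not isolated)
15 | benzylic alcohol ArCH2OH | OCc1cc(CO[Si](C(C)C)(C(C)C)C(C)C)cc(OCc2ccccc2)c1OCOC | intermediate
16 | benzylic bromide ArCH2Br | BrCc1cc(CO[Si](C(C)C)(C(C)C)C(C)C)cc(OCc2ccccc2)c1OCOC | intermediate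
17 | propargyl alcohol (prop-2-yn-1-ol) | C#CCO | starting material
18 | bromomagnesium 3-(bromomagnesio)prop-2-yn-1-olate | Br[Mg]C#CCO[Mg]Br | intermediate (not isolated)
19 | 4-Ar-but-2-yn-1-ol | OCC#CCc1cc(CO[Si](C(C)C)(C(C)C)C(C)C)cc(OCc2ccccc2)c1OCOC | intermediate
20 | methylmagnesium bromide | C[Mg]Br | starting material
21 | vinylmagnesium chelate (3-(ArCH2)-4-methyl-2,5-dihydro-1,2-oxamagnesole, drawn as the monomer) | CC1=C(Cc2cc(CO[Si](C(C)C)(C(C)C)C(C)C)cc(OCc3ccccc3)c2OCOC)[Mg]OC1 | intermediate (not isolated)
22 | (2Z)-4-Ar-3-iodo-2-methylbut-2-en-1-ol | C/C(CO)=C(/I)Cc1cc(CO[Si](C(C)C)(C(C)C)C(C)C)cc(OCc2ccccc2)c1OCOC | intermediate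
23 | (2Z)-4-Ar-1-bromo-3-iodo-2-methylbut-2-ene | C/C(CBr)=C(/I)Cc1cc(CO[Si](C(C)C)(C(C)C)C(C)C)cc(OCc2ccccc2)c1OCOC | intermediate
24 | {[(1R)-2,6,6-trimethylcyclohex-2-en-1-yl]methyl}magnesium iodide | CC1=CCCC(C)(C)[C@H]1C[Mg]I | intermediate (not isolated)
25 | (Z)-vinyl iodide, Heck precursor | CC1=CCCC(C)(C)[C@H]1CC/C(C)=C(\I)Cc1cc(CO[Si](C(C)C)(C(C)C)C(C)C)cc(OCc2ccccc2)c1OCOC | intermediate
26 | cis-fused diene, (5R,10S)-11-Ar-drima-1,8-diene | CC1=C(Cc2cc(CO[Si](C(C)C)(C(C)C)C(C)C)cc(OCc3ccccc3)c2OCOC)[C@@]2(C)C=CCC(C)(C)[C@H]2CC1 | intermediate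
27 | phenol (O2′–H, O3′ benzyl, C5′ CH2OTIPS) | CC1=C(Cc2cc(CO[Si](C(C)C)(C(C)C)C(C)C)cc(OCc3ccccc3)c2O)[C@@]2(C)C=CCC(C)(C)[C@H]2CC1 | intermediate
28 | sodium aryl sulfate (O2′–SO3Na, O3′ benzyl, C5′ CH2OTIPS) | CC1=C(Cc2cc(CO[Si](C(C)C)(C(C)C)C(C)C)cc(OCc3ccccc3)c2OS(=O)(=O)[O-])[C@@]2(C)C=CCC(C)(C)[C@H]2CC1.[Na+] | intermediate
29 | sodium aryl sulfate, ring A saturated, O3′–H, C5′ CH2OTIPS | CC1=C(Cc2cc(CO[Si](C(C)C)(C(C)C)C(C)C)cc(O)c2OS(=O)(=O)[O-])[C@@]2(C)CCCC(C)(C)[C@H]2CC1.[Na+] | intermediate
30 | target, (5R,10S)-11-[3-hydroxy-5-(hydroxymethyl)-2-(sulfooxy)phenyl]drim-8-ene | CC1=C(Cc2cc(CO)cc(O)c2OS(=O)(=O)O)[C@@]2(C)CCCC(C)(C)[C@H]2CC1 | target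

**Totals**

Total step count: 20.
Longest linear sequence: 16 steps (steps 5 to 20, from 5-bromovanillin); the terpenoid branch (steps 1 to 4) joins at step 15.

**The three steps most likely to fail**

1. Step 16 (Heck cyclisation). What may go wrong: carbopalladation of the hindered trisubstituted ring alkene by a tetrasubstituted vinylpalladium is slow, so that reduction of the C–I bond or a 1,4-shift of palladium from C9 to C6′ of the arene takes over. The fallback sets out from 25 and comes back at 26. It closes ring B by palladium-catalysed intramolecular α-alkenylation of a ketone enolate, which makes the same C9–C10 bond with C10 as the nucleophile.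
   - Hydroboration–oxidation of the ring A alkene of 25 (BH3·THF; then NaOH, H2O2) would put boron on the less substituted C1, the iodoalkene being inert, and give the C1 alcohol F1.
   - Dess–Martin oxidation would give the C1 ketone F2; its C10 epimers are immaterial.
   - Pd(PPh3)4 and t-BuOK in THF would couple the more substituted enolate carbon C10 with the vinyl iodide to give the cis-fused C1 ketone F3. Reaction at C2 would need an eight-membered ring, and the tether from C5 again enforces the cis fusion.
   - KN(SiMe3)2 and PhNTf2 would give the C1 enol triflate F4, and formate reduction of the triflate (Pd(OAc)2, PPh3, HCO2H, Bu3N, DMF, 60 °C) returns 26.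

2. Step 13 (anti-carbomagnesiation). What may go wrong: methyl transfer from MeMgBr to an internal alkynol is sluggish, and long exposure to the basic reagent can move the alkyne into conjugation with the arene by propargyl–allenyl isomerisation at the doubly activated C11. The fallback sets out from aryl bromide 12 and comes back at 22. It exchanges the roles, so that the aryl group and not the methyl group is the Grignard partner.
   - Aryllithium 13, made as in step 10, is transmetalated with MgBr2·OEt2 to the arylmagnesium bromide F6.
   - F6 is added, with CuCl as catalyst, to 2-methylbuta-2,3-dien-1-ol F5 that has been deprotonated beforehand with EtMgBr. F5 is a known compound, available in one step from 4-chlorobut-2-yn-1-ol and MeMgBr with CuI.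
   - In this copper-catalysed carbomagnesiation of a 2,3-allenol the aryl group adds to the terminal allene carbon (forming C1′–C11) and magnesium goes to the central carbon C9 under direction by the alkoxide. This gives the same chelate 21, which iodine converts into 22.
   - Steps 10 to 13 are replaced.

3. Step 15 (Grignard coupling). What may go wrong: formation of the hindered homoallylic Grignard reagent is eroded by Wurtz coupling, or the reagent undergoes iodine–magnesium exchange at the vinyl iodide faster than substitution at C7. The fallback sets out from 6 and 23 and comes back at 26. It makes C6 nucleophilic as a sulfone-stabilised carbanion (Julia-type alkylation) and removes the sulfonyl group only after ring closure, because a dissolving metal would also reduce the vinyl iodide.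
   - Sodium benzenesulfinate in DMF at 80 °C would convert 6 into (R)-α-cyclogeranyl phenyl sulfone F7.
   - Deprotonation (n-BuLi, THF, −78 °C) and alkylation with 23 would give the C6-sulfonyl vinyl iodide F8 as both C6 epimers.
   - The Heck conditions of step 16 would give the C6-sulfonyl diene F9.
   - Sodium amalgam (Na/Hg, Na2HPO4, MeOH–THF, −20 °C) would remove the sulfonyl group and give 26.

Further compounds
F1 | step 16 | C1 alcohol from hydroboration of 25 (C1 and C10 epimers) | CC1C(O)CCC(C)(C)[C@H]1CC/C(C)=C(\I)Cc1cc(CO[Si](C(C)C)(C(C)C)C(C)C)cc(OCc2ccccc2)c1OCOC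
F2 | step 16 | C1 ketone (C10 epimers) | CC1C(=O)CCC(C)(C)[C@H]1CC/C(C)=C(\I)Cc1cc(CO[Si](C(C)C)(C(C)C)C(C)C)cc(OCc2ccccc2)c1OCOC
F3 | step 16 | cis-fused 11-Ar-drim-8-en-1-one | CC1=C(Cc2cc(CO[Si](C(C)C)(C(C)C)C(C)C)cc(OCc3ccccc3)c2OCOC)[C@@]2(C)C(=O)CCC(C)(C)[C@H]2CC1
F4 | step 16 | C1 enol triflate of F3 | CC1=C(Cc2cc(CO[Si](C(C)C)(C(C)C)C(C)C)cc(OCc3ccccc3)c2OCOC)[C@@]2(C)C(OS(=O)(=O)C(F)(F)F)=CCC(C)(C)[C@H]2CC1
F5 | step 13 | 2-methylbuta-2,3-dien-1-ol | C=C=C(C)CO
F6 | step 13 | arylmagnesium bromide ArMgBr | Br[Mg]c1cc(CO[Si](C(C)C)(C(C)C)C(C)C)cc(OCc2ccccc2)c1OCOC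
F7 | step 15 | (R)-α-cyclogeranyl phenyl sulfone | CC1=CCCC(C)(C)[C@H]1CS(=O)(=O)c1ccccc1
F8 | step 15 | C6-phenylsulfonyl derivative of 25 (C6 epimers) | CC1=CCCC(C)(C)[C@H]1C(C/C(C)=C(\I)Cc1cc(CO[Si](C(C)C)(C(C)C)C(C)C)cc(OCc2ccccc2)c1OCOC)S(=O)(=O)c1ccccc1
F9 | step 15 | C6-phenylsulfonyl derivative of 26 (C6 epimers) | CC1=C(Cc2cc(CO[Si](C(C)C)(C(C)C)C(C)C)cc(OCc3ccccc3)c2OCOC)[C@@]2(C)C=CCC(C)(C)[C@H]2C(S(=O)(=O)c2ccccc2)C1
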